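**Retrosynthetic overview**

1. The target comes from selective 8-O-acetylation of its diol. The pyran ring is opened at O2–C3 (6-endo 1,6-oxa-Michael addition of the C1 hydroxyl to a 3-alkynylcyclohexenone), and the C4a–C4 bond is cut by a Sonogashira coupling between the (S)-dienyne side chain and a C4a enol triflate.
2. The carbocycle is the first ring formed and is closed at C5–C6 by a Dieckmann-type acylation: a methyl ketone enolate (C5) attacks the carbonyl (C6) of a Seebach 1,3-dioxolan-4-one. This temporary ring is acyl donor, protecting group and chirality carrier, and it leaves as pivalaldehyde, freeing the C7 carbinol.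
3. Enabling feature: in the six-membered carbocycle C5 is a CH between C4a and C6, both at the carbonyl oxidation level (a masked cyclohexane-1,3-dione). C6, C7, the 7-methyl and the 7-oxygen are the carboxyl, α-carbon, methyl and hydroxyl of L-lactic acid.
4. The open-chain precursor comes from an Evans syn aldol (C8–C8a bond) between a 3-silyloxypropanoyl imide and the lactate-derived quaternary aldehyde. The dienyne comes from (S)-2-methylbutan-1-ol by oxidation, Wittig and Horner–Wadsworth–Emmons steps.
5. Ring order: dioxolanone (bought, temporary), carbocycle (step 11), pyran (step 14).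

Key step: step 11

Remark: atom labels C1 to C8a are the isochromene positions of the target and are used for the corresponding atoms of every intermediate; the Seebach dioxolanone of L-lactic acid and 3-silyloxypropanoic acid are taken as purchasable.

**Route**

Step 1
Reactants: 1 (S)-2-methylbutan-1-ol
Product: 2 (S)-2-methylbutanal
Conditions: TEMPO (cat.), KBr (cat.), NaOCl, NaHCO3, CH2Cl2/H2O, 0 °C; used as a dried CH2Cl2 solution
Reagents that add atoms: none
Why: Anelli (TEMPO/NaOCl) oxidation of a primary alcohol stops at the aldehyde, and the buffered two-phase medium should leave the α-stereocenter untouched.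

Step 2
Reactants: 2 (S)-2-methylbutanal; 3 2-(triphenylphosphoranylidene)propanal
Product: 4 (2E,4S)-2,4-dimethylhex-2-enal
Conditions: toluene, 80 °C
Reagents that add atoms: none
Why: Wittig olefination with a formyl-stabilised ylide should give the (E)-trisubstituted enal under thermodynamic control without touching the allylic stereocenter.

Step 3
Reactants: 4 (2E,4S)-2,4-dimethylhex-2-enal; 5 diethyl [3-(trimethylsilyl)prop-2-yn-1-yl]phosphonate
Product: 6 trimethyl[(3E,5E,7S)-5,7-dimethylnona-3,5-dien-1-yn-1-yl]silane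
Conditions: LiN(SiMe3)2, THF, −78 °C to rt; aq. NH4Cl
Reagents that add atoms: none
Why: Horner–Wadsworth–Emmons olefination with the propargylic phosphonate anion should form the new disubstituted alkene with (E) geometry, any minor (Z) isomer being removed by chromatography.

Step 4
Reactants: 6 trimethyl[(3E,5E,7S)-5,7-dimethylnona-3,5-dien-1-yn-1-yl]silane
Product: 7 (3E,5E,7S)-5,7-dimethylnona-3,5-dien-1-yne
Conditions: K2CO3 (cat.), MeOH, 0 °C to rt
Reagents that add atoms: none
Why: base-catalysed methanolysis of the alkynyl C–Si bond (protodesilylation) frees the terminal alkyne and leaves the diene alone.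

Step 5
Reactants: 8 (2S,5S)-2-tert-butyl-5-methyl-1,3-dioxolan-4-one
Product: 9 (2S,4R)-2-tert-butyl-4-methyl-5-oxo-1,3-dioxolane-4-carbaldehyde
Conditions: LiN(iPr)2, THF, −78 °C; N-methoxy-N-methylformamide, −78 °C; aq. NH4Cl
Reagents that add atoms: N-methoxy-N-methylformamide O=CN(C)OC
Why: Claisen-type C-formylation of the Seebach lithium enolate by a Weinreb formamide; the electrophile should enter anti to the tert-butyl group (self-regeneration of stereocenters), so the lactic acid configuration is retained at the new quaternary center, and the chelated tetrahedral adduct prevents a second addition.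

Step 6
Reactants: 10 3-[(tert-butyldimethylsilyl)oxy]propanoic acid; 11 (R)-4-benzyl-1,3-oxazolidin-2-one
Product: 13 (R)-4-benzyl-3-{3-[(tert-butyldimethylsilyl)oxy]propanoyl}-1,3-oxazolidin-2-one, via mixed pivalic anhydride 12 (not isolated)
Conditions: pivaloyl chloride, Et3N, THF, −20 °C; then LiCl, 11, −20 °C to rt
Reagents that add atoms: none
Why: N-acylation of the oxazolidinone through the mixed pivalic anhydride with LiCl/Et3N activation is the standard imide formation and creates no stereocenter.

Step 7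
Reactants: 13 (R)-4-benzyl-3-{3-[(tert-butyldimethylsilyl)oxy]propanoyl}-1,3-oxazolidin-2-one; 9 (2S,4R)-2-tert-butyl-4-methyl-5-oxo-1,3-dioxolane-4-carbaldehyde
Product: 14 (R)-4-benzyl-3-[(2R,3R)-3-[(2S,4R)-2-tert-butyl-4-methyl-5-oxo-1,3-dioxolan-4-yl]-2-{[(tert-butyldimethylsilyl)oxy]methyl}-3-hydroxypropanoyl]-1,3-oxazolidin-2-one
Conditions: Bu2BOTf, iPr2NEt, CH2Cl2, 0 °C; then 9, −78 to 0 °C; pH 7 buffer, MeOH, H2O2
Reagents that add atoms: none
Why: Evans syn aldol addition through the (Z)-boron enolate and a chair transition state; the (R)-benzyl auxiliary should set both new centers (C8a and C8, 2R,3R) and override the small bias of the non-enolisable α-quaternary aldehyde.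

Step 8
Reactants: 14 (the aldol adduct of step 7)
Product: 15 (2R,3R)-3-[(2S,4R)-2-tert-butyl-4-methyl-5-oxo-1,3-dioxolan-4-yl]-2-{[(tert-butyldimethylsilyl)oxy]methyl}-3-hydroxy-N-methoxy-N-methylpropanamide
Conditions: AlMe3, MeNH(OMe)·HCl, CH2Cl2, −15 to 0 °C; aq. HCl work-up
Reagents that add atoms: N,O-dimethylhydroxylamine hydrochloride CNOC.Cl
Why: Weinreb transamidation with the aluminium amide is accelerated by the free β-hydroxyl and should cleave the exocyclic imide carbonyl in preference to the hindered dioxolanone.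

Step 9
Reactants: 15 (the hydroxy Weinreb amide of step 8)
Product: 16 (2R,3R)-3-[(2S,4R)-2-tert-butyl-4-methyl-5-oxo-1,3-dioxolan-4-yl]-3-[(tert-butyldimethylsilyl)oxy]-2-{[(tert-butyldimethylsilyl)oxy]methyl}-N-methoxy-N-methylpropanamide
Conditions: TBSOTf, 2,6-lutidine, CH2Cl2, −78 to 0 °C
Reagents that add atoms: tert-butyldimethylsilyl trifluoromethanesulfonate CC(C)(C)[Si](C)(C)OS(=O)(=O)C(F)(F)F
Why: silyl ether formation at the hindered secondary alcohol with the silyl triflate blocks retro-aldol cleavage in the later base steps.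

Step 10
Reactants: 16 (the bis-silyl Weinreb amide of step 9)
Product: 17 (2S,5R)-2-tert-butyl-5-[(1R,2R)-1-[(tert-butyldimethylsilyl)oxy]-2-{[(tert-butyldimethylsilyl)oxy]methyl}-3-oxobutyl]-5-methyl-1,3-dioxolan-4-one
Conditions: MeMgBr, THF, −78 to 0 °C; aq. NH4Cl
Reagents that add atoms: methylmagnesium bromide C[Mg]Br
Why: Grignard addition to a Weinreb amide stops at the ketone through the chelated tetrahedral intermediate, and the amide should react faster than the neopentyl-type dioxolanone carbonyl.

Step 11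
Reactants: 17 (the methyl ketone of step 10)
Product: 18 (4R,5R,6R)-5-[(tert-butyldimethylsilyl)oxy]-6-{[(tert-butyldimethylsilyl)oxy]methyl}-4-hydroxy-4-methylcyclohexane-1,3-dione
Conditions: LiN(SiMe3)2 (3.2 equiv), THF, −78 to −20 °C; aq. NH4Cl
Reagents that add atoms: none
Why: Kinetic deprotonation of the methyl group (C5) gives the less substituted lithium enolate, whose carbon adds to the dioxolanone carbonyl (C6); the tetrahedral intermediate collapses by expelling the acetal oxygen, the hemiacetal alkoxide loses pivalaldehyde to leave the C7 alkoxide, and proton transfer gives the lithium diketonate as the thermodynamic sink. The closest known reaction type is the Dieckmann (intramolecular Claisen) condensation of a ketone enolate with an ester-type carbonyl to a cyclohexane-1,3-dione, here with a 1,3-dioxolan-4-one as acyl donor. The carbocycle closes in the 6-(enolexo)-exo-trig mode, and the temporary dioxolanone ring is opened in the same event. No stereocenter is formed: C7 is quaternary, C8 has no acidic hydrogen, and C8a is left alone because its hindered methine is deprotonated more slowly than the methyl group at −78 °C and the product is protected as its diketonate. The step needs enolisation at C5 and not at C8a (a C8a enolate would eliminate a silanolate) and C- rather than O-acylation; the amide base at low temperature should secure the first, only C-attack gives an unstrained six-membered ring, and the excess LiN(SiMe3)2 removes the released pivalaldehyde as its N-silyl imine so that it cannot capture uncyclised enolate.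

Step 12
Reactants: 18 (the dione of step 11)
Product: 19 (4R,5R,6R)-5-[(tert-butyldimethylsilyl)oxy]-6-{[(tert-butyldimethylsilyl)oxy]methyl}-4-hydroxy-4-methyl-3-oxocyclohex-1-en-1-yl trifluoromethanesulfonate
Conditions: PhNTf2, Et3N, DMAP (cat.), CH2Cl2, 0 °C
Reagents that add atoms: N-phenylbis(trifluoromethanesulfonimide) O=S(=O)(N(c1ccccc1)S(=O)(=O)C(F)(F)F)C(F)(F)F
Why: O-sulfonylation of the vinylogous acid (enol triflate formation) should occur at the C4a oxygen because the C6 oxygen is hydrogen-bonded to and shielded by the adjacent tertiary carbinol, which itself is inert to this reagent as a neutral alcohol.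

Step 13
Reactants: 19 (the enol triflate of step 12); 7 (3E,5E,7S)-5,7-dimethylnona-3,5-dien-1-yne
Product: 20 (4R,5R,6R)-5-[(tert-butyldimethylsilyl)oxy]-4-{[(tert-butyldimethylsilyl)oxy]methyl}-3-[(3E,5E,7S)-5,7-dimethylnona-3,5-dien-1-yn-1-yl]-6-hydroxy-6-methylcyclohex-2-en-1-one
Conditions: Pd(PPh3)2Cl2 (5 mol %), CuI (10 mol %), Et3N, THF, rt, degassed
Reagents that add atoms: none
Why: Sonogashira coupling; the electron-poor vinylogous acyl triflate adds readily to zerovalent palladium, and the alkene geometries and stereocenters of both partners are not involved.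

Step 14
Reactants: 20 (the bis-silyl enynone of step 13)
Product: 22 (7R,8R,8aR)-3-[(1E,3E,5S)-3,5-dimethylhepta-1,3-dien-1-yl]-7,8-dihydroxy-7-methyl-1,7,8,8a-tetrahydro-6H-isochromen-6-one, via diol enynone 21 (not isolated)
Conditions: HF·pyridine, pyridine, THF, 0 °C to rt; then DBU (0.1 equiv), CH2Cl2, 0 °C
Reagents that add atoms: none
Why: fluoride desilylation followed by base-catalysed intramolecular 1,6-oxa-Michael addition (6-endo-dig) of the C1 hydroxyl to the δ-carbon C3 of the enynone and protonation at C4; conjugate-addition polarity directs the oxygen to C3 and not to C4, the C8 hydroxyl could only close a strained bridged ring, and no stereocenter is formed.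

Step 15
Reactants: 22 (the diol of step 14)
Product: 23 (7R,8R,8aR)-3-[(1E,3E,5S)-3,5-dimethylhepta-1,3-dien-1-yl]-7-hydroxy-7-methyl-6-oxo-6,7,8,8a-tetrahydro-1H-isochromen-8-yl acetate (target)
Conditions: Ac2O, pyridine, CH2Cl2, 0 °C to rt
Reagents that add atoms: acetic anhydride CC(=O)OC(C)=O
Why: chemoselective esterification of the secondary C8 hydroxyl; the tertiary α-ketol hydroxyl at C7 should not react under these mild conditions, and pyridine is too weak a base to remove the C8a hydrogen.

**Compound list**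

1 | (S)-2-methylbutan-1-ol | CC[C@H](C)CO | starting material
2 | (S)-2-methylbutanal | CC[C@H](C)C=O | intermediate
3 | 2-(triphenylphosphoranylidene)propanal | CC(C=O)=P(c1ccccc1)(c1ccccc1)c1ccccc1 | starting material
4 | (2E,4S)-2,4-dimethylhex-2-enal | CC[C@H](C)/C=C(C)/C=O | intermediate
5 | diethyl [3-(trimethylsilyl)prop-2-yn-1-yl]phosphonate | CCOP(=O)(CC#C[Si](C)(C)C)OCC | starting material
6 | trimethyl[(3E,5E,7S)-5,7-dimethylnona-3,5-dien-1-yn-1-yl]silane | CC[C@H](C)/C=C(C)/C=C/C#C[Si](C)(C)C | intermediate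
7 | (3E,5E,7S)-5,7-dimethylnona-3,5-dien-1-yne | CC[C@H](C)/C=C(C)/C=C/C#C | intermediate
8 | (2S,5S)-2-tert-butyl-5-methyl-1,3-dioxolan-4-one | C[C@@H]1O[C@H](C(C)(C)C)OC1=O | starting material
9 | (2S,4R)-2-tert-butyl-4-methyl-5-oxo-1,3-dioxolane-4-carbaldehyde | C[C@]1(C=O)O[C@H](C(C)(C)C)OC1=O | intermediate
10 | 3-[(tert-butyldimethylsilyl)oxy]propanoic acid | CC(C)(C)[Si](C)(C)OCCC(=O)O | starting material
11 | (R)-4-benzyl-1,3-oxazolidin-2-one | O=C1N[C@H](Cc2ccccc2)CO1 | starting material
12 | 3-[(tert-butyldimethylsilyl)oxy]propanoic pivalic anhydride | CC(C)(C)[Si](C)(C)OCCC(=O)OC(=O)C(C)(C)C | intermediate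
13 | (R)-4-benzyl-3-{3-[(tert-butyldimethylsilyl)oxy]propanoyl}-1,3-oxazolidin-2-one | CC(C)(C)[Si](C)(C)OCCC(=O)N1[C@H](Cc2ccccc2)COC1=O | intermediate
14 | (R)-4-benzyl-3-[(2R,3R)-3-[(2S,4R)-2-tert-butyl-4-methyl-5-oxo-1,3-dioxolan-4-yl]-2-{[(tert-butyldimethylsilyl)oxy]methyl}-3-hydroxypropanoyl]-1,3-oxazolidin-2-one | CC(C)(C)[C@@H]1OC(=O)[C@](C)(O1)[C@H](O)[C@@H](CO[Si](C)(C)C(C)(C)C)C(=O)N2[C@H](Cc3ccccc3)COC2=O | intermediate
15 | (2R,3R)-3-[(2S,4R)-2-tert-butyl-4-methyl-5-oxo-1,3-dioxolan-4-yl]-2-{[(tert-butyldimethylsilyl)oxy]methyl}-3-hydroxy-N-methoxy-N-methylpropanamide | CC(C)(C)[C@@H]1OC(=O)[C@](C)(O1)[C@H](O)[C@@H](CO[Si](C)(C)C(C)(C)C)C(=O)N(C)OC | intermediate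
16 | (2R,3R)-3-[(2S,4R)-2-tert-butyl-4-methyl-5-oxo-1,3-dioxolan-4-yl]-3-[(tert-butyldimethylsilyl)oxy]-2-{[(tert-butyldimethylsilyl)oxy]methyl}-N-methoxy-N-methylpropanamide | CC(C)(C)[C@@H]1OC(=O)[C@](C)(O1)[C@H](O[Si](C)(C)C(C)(C)C)[C@@H](CO[Si](C)(C)C(C)(C)C)C(=O)N(C)OC | intermediate
17 | (2S,5R)-2-tert-butyl-5-[(1R,2R)-1-[(tert-butyldimethylsilyl)oxy]-2-{[(tert-butyldimethylsilyl)oxy]methyl}-3-oxobutyl]-5-methyl-1,3-dioxolan-4-one | CC(C)(C)[C@@H]1OC(=O)[C@](C)(O1)[C@H](O[Si](C)(C)C(C)(C)C)[C@@H](CO[Si](C)(C)C(C)(C)C)C(C)=O | intermediate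
18 | (4R,5R,6R)-5-[(tert-butyldimethylsilyl)oxy]-6-{[(tert-butyldimethylsilyl)oxy]methyl}-4-hydroxy-4-methylcyclohexane-1,3-dione | O=C1CC(=O)[C@](C)(O)[C@H](O[Si](C)(C)C(C)(C)C)[C@H]1CO[Si](C)(C)C(C)(C)C | intermediate
19 | (4R,5R,6R)-5-[(tert-butyldimethylsilyl)oxy]-6-{[(tert-butyldimethylsilyl)oxy]methyl}-4-hydroxy-4-methyl-3-oxocyclohex-1-en-1-yl trifluoromethanesulfonate | FC(F)(F)S(=O)(=O)OC1=CC(=O)[C@](C)(O)[C@H](O[Si](C)(C)C(C)(C)C)[C@H]1CO[Si](C)(C)C(C)(C)C | intermediate
20 | (4R,5R,6R)-5-[(tert-butyldimethylsilyl)oxy]-4-{[(tert-butyldimethylsilyl)oxy]methyl}-3-[(3E,5E,7S)-5,7-dimethylnona-3,5-dien-1-yn-1-yl]-6-hydroxy-6-methylcyclohex-2-en-1-one | CC[C@H](C)/C=C(C)/C=C/C#CC1=CC(=O)[C@](C)(O)[C@H](O[Si](C)(C)C(C)(C)C)[C@H]1CO[Si](C)(C)C(C)(C)C | intermediate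
21 | (4R,5R,6R)-3-[(3E,5E,7S)-5,7-dimethylnona-3,5-dien-1-yn-1-yl]-5,6-dihydroxy-4-(hydroxymethyl)-6-methylcyclohex-2-en-1-one | CC[C@H](C)/C=C(C)/C=C/C#CC1=CC(=O)[C@](C)(O)[C@H](O)[C@H]1CO | intermediate
22 | (7R,8R,8aR)-3-[(1E,3E,5S)-3,5-dimethylhepta-1,3-dien-1-yl]-7,8-dihydroxy-7-methyl-1,7,8,8a-tetrahydro-6H-isochromen-6-one | CC[C@H](C)/C=C(C)/C=C/C1=CC2=CC(=O)[C@](C)(O)[C@H](O)[C@H]2CO1 | intermediate
23 | (7R,8R,8aR)-3-[(1E,3E,5S)-3,5-dimethylhepta-1,3-dien-1-yl]-7-hydroxy-7-methyl-6-oxo-6,7,8,8a-tetrahydro-1H-isochromen-8-yl acetate | CC[C@H](C)/C=C(C)/C=C/C1=CC2=CC(=O)[C@](C)(O)[C@H](OC(C)=O)[C@H]2CO1 | target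

**Step count and risks**

Total step count: 15. Longest linear sequence: 10 steps (step 5, then steps 7 to 15, from 8 to 23).

Steps most likely to fail:

1. Step 11. What may go wrong: the pivalaldehyde released by each ring closure may capture enolate that has not yet cyclised, and slow acylation at the neopentyl-type carbonyl gives time for proton transfer to C8a followed by β-elimination of a silanolate. Fallback (lactone ring switch), setting out from 17: HF·pyridine in THF/pyridine at 0 °C should remove only the primary silyl ether, and catalytic camphorsulfonic acid in CH2Cl2 lets the freed C1 hydroxyl lactonise onto the dioxolanone, so that pivalaldehyde is expelled before any enolate exists. This gives the keto lactone (3R,4R,5R)-5-acetyl-4-[(tert-butyldimethylsilyl)oxy]-3-hydroxy-3-methyloxan-2-one F1. LiN(SiMe3)2 (3 equiv, THF, −78 °C) then closes the same C5–C6 bond by Dieckmann acyl transfer from the δ-lactone, which opens to (4R,5R,6R)-5-[(tert-butyldimethylsilyl)oxy]-4-hydroxy-6-(hydroxymethyl)-4-methylcyclohexane-1,3-dione F2. TBSCl and imidazole in DMF silylate the primary hydroxyl only and bring the route back to 18.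

2. Step 12. What may go wrong: sulfonylation at the C6 enol oxygen instead of the C4a oxygen, or at both. Fallback (Stork–Danheiser transposition, which needs the opposite O-selectivity), setting out from 18: TMSCHN2 in MeOH/toluene gives the vinylogous methyl ester with the methoxy group on C6, (4R,5R,6R)-5-[(tert-butyldimethylsilyl)oxy]-6-{[(tert-butyldimethylsilyl)oxy]methyl}-4-hydroxy-3-methoxy-4-methylcyclohex-2-en-1-one F3, separated from its regioisomer. The lithium acetylide of 7 (n-BuLi, THF, −78 °C, 2.5 equiv to allow for the free carbinol) adds 1,2 to the C4a carbonyl, and work-up with dilute aqueous HCl hydrolyses the enol ether with loss of water and methanol, which comes back to the route at 20. Whichever enol oxygen proves the more reactive, one of the two sequences should reach 20.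

3. Step 5. What may go wrong: decomposition of the dioxolanone enolate above −70 °C, or aldol capture of the newly formed aldehyde by unreacted enolate. Fallback (hydroxymethylation, then oxidation), setting out from 8: LiN(iPr)2 at −78 °C and gaseous formaldehyde (cracked paraformaldehyde) should give, again anti to the tert-butyl group, (2S,5R)-2-tert-butyl-5-(hydroxymethyl)-5-methyl-1,3-dioxolan-4-one F4. Dess–Martin periodinane in CH2Cl2 oxidises it to 9.

Further compounds
F1 | step 11 | (3R,4R,5R)-5-acetyl-4-[(tert-butyldimethylsilyl)oxy]-3-hydroxy-3-methyloxan-2-one | O=C1[C@](C)(O)[C@H](O[Si](C)(C)C(C)(C)C)[C@H](C(C)=O)CO1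
F2 | step 11 | (4R,5R,6R)-5-[(tert-butyldimethylsilyl)oxy]-4-hydroxy-6-(hydroxymethyl)-4-methylcyclohexane-1,3-dione | O=C1CC(=O)[C@](C)(O)[C@H](O[Si](C)(C)C(C)(C)C)[C@H]1CO
F3 | step 12 | (4R,5R,6R)-5-[(tert-butyldimethylsilyl)oxy]-6-{[(tert-butyldimethylsilyl)oxy]methyl}-4-hydroxy-3-methoxy-4-methylcyclohex-2-en-1-one | O=C1C=C(OC)[C@](C)(O)[C@H](O[Si](C)(C)C(C)(C)C)[C@H]1CO[Si](C)(C)C(C)(C)C
F4 | step 5 | (2S,5R)-2-tert-butyl-5-(hydroxymethyl)-5-methyl-1,3-dioxolan-4-one | C[C@]1(CO)O[C@H](C(C)(C)C)OC1=O
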